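**Strategy**

The route rests on closing ring B last, at C6–C7. A dimethylaluminium chloride-promoted type 2 carbonyl-ene reaction of the C6 aldehyde on ring A with the 2-propenyl group on C9 forms that bond, closes the six-membered ring and turns the C17 methyl into the C8=C17 methylene in one operation; C7–C9 and C11–C17 are (R)-linalool, transposed onto C10 by a Claisen rearrangement. The precursor is a ring A aldehyde ester with C18, C6 and the C9 arm on one face, as the cis fusion demands: a Diels–Alder adduct fixes C4 and C5, then the linalool unit and finally the C20 methyl, trans to C6, are put on C10.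

Key step: step 15

Remarks
- Labdane numbering is used throughout (ring A: C1–C5, C10; ring B: C5–C10; C18 and C19 are the methyl and carboxyl carbons on C4, C20 the methyl on C10); β is the face of C20. "6,7-Seco" names lack the C6–C7 bond. The target is taken as drawn: 5β-H (cis A/B fusion), 4β-carboxyl, 9α-H, 13R.
- Assumption: a C5 methylene or enol flanked by quaternary C4 and C10 would take up hydrogen on the face away from the axial C19/C20 pair and place C6 trans to the C10 arm (trans-fused series). C6 is therefore in place before C10 is completed.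
- Assumption: the (2S,5S) auxiliary is taken to give the (1S,6S) enone; if induction runs the other way, its enantiomer is used.
- Salts that differ from a numbered compound only by a proton (enolates, alkoxides, carboxylates) are not numbered separately.

**Route**

Step 1
Reactants: 1 2,2-dimethoxyacetaldehyde; 2 methyl 2-(triphenylphosphoranylidene)propanoate
Product: 3 methyl (2E)-4,4-dimethoxy-2-methylbut-2-enoate
Conditions: toluene, 60 °C
Reagents that add atoms: none
Why: Wittig olefination with an ester-stabilised ylide gives the E enoate (ester trans to the acetal carbon), the geometry that later places C19 trans to C6.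

Step 2
Reactants: 4 (3E)-4-methoxybut-3-en-2-one; 5 (2S,5S)-2,5-diphenylpyrrolidine
Product: 6 (3E)-4-[(2S,5S)-2,5-diphenylpyrrolidin-1-yl]but-3-en-2-one
Conditions: MeOH, 50 °C
Reagents that add atoms: none
Why: Conjugate addition–elimination of the amine at the beta-methoxy enone (vinylogous transamidation) gives the E vinylogous amide without touching the pyrrolidine stereocentres.

Step 3
Reactants: 6 (3E)-4-[(2S,5S)-2,5-diphenylpyrrolidin-1-yl]but-3-en-2-one
Product: 7 (2S,5S)-1-[(1E)-3-(tert-butyldimethylsilyloxy)buta-1,3-dien-1-yl]-2,5-diphenylpyrrolidine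
Conditions: KN(SiMe3)2, THF, −78 °C; then t-BuMe2SiCl, −78 °C to rt
Reagents that add atoms: tert-butyl(chloro)dimethylsilane, CC(C)(C)[Si](C)(C)Cl
Why: Deprotonation of the methyl ketone and O-silylation of the enolate (silyl enol ether formation) gives the 1-amino-3-siloxy diene, which is used without chromatography.

Step 4
Reactants: 3 methyl (2E)-4,4-dimethoxy-2-methylbut-2-enoate; 7 (2S,5S)-1-[(1E)-3-(tert-butyldimethylsilyloxy)buta-1,3-dien-1-yl]-2,5-diphenylpyrrolidine
Product: 10 methyl (1S,6S)-6-(dimethoxymethyl)-1-methyl-4-oxocyclohex-2-ene-1-carboxylate, via silyl enol ether cycloadduct 8 (not isolated), via beta-amino ketone 9 (not isolated)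
Conditions: toluene, 80 °C, sealed; then Bu4NF, AcOH, THF, 0 °C to rt
Reagents that add atoms: none
Why: Diels–Alder reaction of the electron-rich 1-amino-3-siloxy diene with the enoate: the methylene terminus of the diene bonds to the enoate beta-carbon (C5) and the amino-bearing terminus to C4, suprafacial addition to the E alkene makes the ester (C19) trans to the acetal carbon (C6), a phenyl group of the C2-symmetric pyrrolidine blocks one diene face and should set the absolute sense, and desilylation followed by E1cB loss of the amine unmasks the enone and erases the amine-bearing centre.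

Step 5
Reactants: 11 (R)-linalool
Product: 12 triethyl{[(3R)-3,7-dimethylocta-1,6-dien-3-yl]oxy}silane
Conditions: Et3SiOTf, 2,6-lutidine, CH2Cl2, −78 to 0 °C
Reagents that add atoms: triethylsilyl trifluoromethanesulfonate, CC[Si](CC)(CC)OS(=O)(=O)C(F)(F)F
Why: Silylation with a silyl triflate and a hindered pyridine base is the standard protection of a tertiary alcohol and does not involve the C13 stereocentre.

Step 6
Reactants: 12 triethyl{[(3R)-3,7-dimethylocta-1,6-dien-3-yl]oxy}silane
Product: 14 (2E,6R)-2,6-dimethyl-6-(triethylsilyloxy)octa-2,7-dien-1-ol, via (2E)-enal 13 (not isolated)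
Conditions: SeO2 (0.3 equiv), t-BuOOH, salicylic acid (cat.), CH2Cl2, rt; then NaBH4, MeOH, 0 °C
Reagents that add atoms: tert-butyl hydroperoxide, CC(C)(C)OO; selenium dioxide, O=[Se]=O
Why: Selenium dioxide allylic oxidation (ene reaction, then [2,3]-sigmatropic shift) attacks the E methyl of the trisubstituted alkene with retention of its geometry, the vinyl group having no allylic hydrogen, and borohydride returns any over-oxidised enal to the E allylic alcohol.

Step 7
Reactants: 14 (2E,6R)-2,6-dimethyl-6-(triethylsilyloxy)octa-2,7-dien-1-ol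
Product: 15 (2E,6R)-2,6-dimethyl-6-(triethylsilyloxy)octa-2,7-dien-1-yl methanesulfonate
Conditions: MeSO2Cl, Et3N, CH2Cl2, −40 °C; used crude
Reagents that add atoms: methanesulfonyl chloride, CS(=O)(=O)Cl
Why: Sulfonylation of the primary allylic alcohol is fast at low temperature, leaves the E alkene and the silyl ether untouched and supplies a hard leaving group for O-alkylation.

Step 8
Reactants: 10 methyl (1S,6S)-6-(dimethoxymethyl)-1-methyl-4-oxocyclohex-2-ene-1-carboxylate; 15 (2E,6R)-2,6-dimethyl-6-(triethylsilyloxy)octa-2,7-dien-1-yl methanesulfonate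
Product: 16 methyl (1S,6S)-6-(dimethoxymethyl)-4-{[(2E,6R)-2,6-dimethyl-6-(triethylsilyloxy)octa-2,7-dien-1-yl]oxy}-1-methylcyclohexa-2,4-diene-1-carboxylate
Conditions: KN(SiMe3)2, THF, −78 °C; 18-crown-6, DMPU; then 15, −78 to −20 °C
Reagents that add atoms: none
Why: Deprotonation can only occur at C10 (C4 is quaternary), and the crown-separated potassium dienolate should be alkylated on oxygen by the hard allylic sulfonate in a dipolar medium (Williamson-type O-alkylation of an enolate), attack through C10 being slowed by the neighbouring C5 acetal; no stereocentre changes.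

Step 9
Reactants: 16 methyl (1S,6S)-6-(dimethoxymethyl)-4-{[(2E,6R)-2,6-dimethyl-6-(triethylsilyloxy)octa-2,7-dien-1-yl]oxy}-1-methylcyclohexa-2,4-diene-1-carboxylate
Product: 17 methyl 6,6-dimethoxy-1-oxo-13-(triethylsilyloxy)-20-nor-6,7-secolabda-2,7,14-trien-19-oate (C9 arm on C10 trans to C6)
Conditions: toluene, 110 °C, sealed, base-washed glass
Reagents that add atoms: none
Why: Claisen rearrangement through a chair transition state forms C9–C10 and the 2-propenyl group; the allyl unit should reach C10 on the ring face away from the C5 acetal carbon (1,2-induction), and with the E alkene this fixes C9 in the required sense, while C10 itself is set again in step 10.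

Step 10
Reactants: 17 methyl 6,6-dimethoxy-1-oxo-13-(triethylsilyloxy)-20-nor-6,7-secolabda-2,7,14-trien-19-oate
Product: 18 methyl 6,6-dimethoxy-1-oxo-13-(triethylsilyloxy)-6,7-secolabda-2,7,14-trien-19-oate (10β-methyl; C9 arm cis to C6)
Conditions: LiN(iPr)2, THF, −78 °C; then MeI, DMPU, −78 to −20 °C
Reagents that add atoms: iodomethane, CI
Why: The only acidic hydrogen is on C10, and C-methylation of the planar enolate (enolate alkylation) should occur anti to the neighbouring C5 acetal carbon, so the C20 methyl becomes trans to C6 and the linalool arm is pushed cis to C6, the relationship a cis ring fusion requires.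

Step 11
Reactants: 18 methyl 6,6-dimethoxy-1-oxo-13-(triethylsilyloxy)-6,7-secolabda-2,7,14-trien-19-oate
Product: 19 methyl 6,6-dimethoxy-1-oxo-13-(triethylsilyloxy)-6,7-secolabda-7,14-dien-19-oate
Conditions: [(Ph3P)CuH]6 (0.4 equiv), H2O (2 equiv), benzene/THF, rt
Reagents that add atoms: none
Why: Conjugate reduction by the phosphine-stabilised copper hydride is selective for the enone C2=C3 bond over the three isolated alkenes, the ester and the acetal, and creates no stereocentre.

Step 12
Reactants: 19 methyl 6,6-dimethoxy-1-oxo-13-(triethylsilyloxy)-6,7-secolabda-7,14-dien-19-oate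
Product: 20 C1 tosylhydrazone of 19
Conditions: TsNHNH2, pyridinium p-toluenesulfonate (cat.), MeOH/THF, 60 °C
Reagents that add atoms: 4-methylbenzenesulfonohydrazide, Cc1ccc(cc1)S(=O)(=O)NN
Why: Condensation of the ketone with the sulfonyl hydrazide gives the tosylhydrazone; the C1 carbonyl has a methylene on one side and stays accessible, and the dimethyl acetal is stable in methanol.

Step 13
Reactants: 20 C1 tosylhydrazone of 19
Product: 22 methyl 6,6-dimethoxy-13-(triethylsilyloxy)-6,7-secolabda-7,14-dien-19-oate, via N-boryl hydrazide 21 (not isolated)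
Conditions: catecholborane, CHCl3, 0 °C to rt; then NaOAc·3H2O, 60 °C
Reagents that add atoms: none
Why: Hydride transfer from catecholborane to the C=N bond, then acetate-induced loss of sulfinate and boron, gives an alkyl diazene that expels N2 (tosylhydrazone reduction to a methylene), under conditions that do not hydroborate unactivated alkenes.

Step 14
Reactants: 22 methyl 6,6-dimethoxy-13-(triethylsilyloxy)-6,7-secolabda-7,14-dien-19-oate
Product: 23 methyl 6-oxo-13-(triethylsilyloxy)-6,7-secolabda-7,14-dien-19-oate (ring A aldehyde ester; formyl cis to the C10 arm)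
Conditions: oxalic acid (5% aq.) on silica gel, CH2Cl2, rt
Reagents that add atoms: water, O
Why: Acid-catalysed acetal hydrolysis through the oxocarbenium ion is helped by relief of crowding between the two quaternary carbons, while the weak acid should spare the tertiary silyl ether and not enolise the aldehyde, so the C5 configuration is kept.

Step 15
Reactants: 23 methyl 6-oxo-13-(triethylsilyloxy)-6,7-secolabda-7,14-dien-19-oate
Product: 24 methyl 6β-hydroxy-13-(triethylsilyloxy)-5β-labda-8(17),14-dien-19-oate
Conditions: Me2AlCl (2.2 equiv), CH2Cl2, −78 to −40 °C; then aq. NaHCO3, sodium potassium tartrate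
Reagents that add atoms: none
Why: Me2AlCl binds the aldehyde oxygen, and the 1,1-disubstituted alkene attacks C6 through its terminal carbon C7 while a C17 hydrogen passes to oxygen in a six-membered ene array; the closest known reaction type is the dimethylaluminium chloride-promoted type 2 intramolecular carbonyl-ene cyclisation of 5-methylhex-5-enals to 3-methylenecyclohexanols. Ring B closes as a six-membered ring in the type 2 mode, the ene unit being joined to the tether through its central carbon C8, so the new alkene can only be the exocyclic C8=C17 methylene. The one new stereocentre, C6, follows from the chair-like transition state on the pre-set C5/C9/C10 array and is drawn as the 6β (6R) alcohol; it is removed in steps 16 and 17, so either epimer would serve. The cis ring fusion is not created here but inherited from the cis C5 formyl/C10 arm relationship of 23. The step needs hydrogen transfer from C17 and not from C9, which the tether enforces because the C9 hydrogen lies inside the forming ring and cannot reach oxygen. It also needs the tertiary allylic silyl ether to survive, hence the low temperature and a reagent whose methyl groups scavenge protons as methane.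

Step 16
Reactants: 24 methyl 6β-hydroxy-13-(triethylsilyloxy)-5β-labda-8(17),14-dien-19-oate
Product: 26 O-(C6) S-methyl dithiocarbonate of 24, via sodium xanthate 25 (not isolated)
Conditions: NaH, imidazole (cat.), THF, 0 °C to rt; CS2; then MeI
Reagents that add atoms: carbon disulfide, S=C=S; iodomethane, CI
Why: Xanthate formation (alkoxide addition to CS2, then S-methylation) works for hindered secondary alcohols and leaves the C6 configuration and the non-enolisable ester unchanged.

Step 17
Reactants: 26 O-(C6) S-methyl dithiocarbonate of 24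
Product: 27 methyl 13-(triethylsilyloxy)-5β-labda-8(17),14-dien-19-oate
Conditions: Bu3SnH, AIBN (cat.), toluene, 110 °C
Reagents that add atoms: none
Why: Barton–McCombie deoxygenation: the stannyl radical adds to the thiocarbonyl group, the secondary C6 radical is released and should be reduced by Bu3SnH faster than it can engage the homoallylic C8=C17 bond, so C6 becomes a methylene and the stereocentre made in the key step disappears.

Step 18
Reactants: 27 methyl 13-(triethylsilyloxy)-5β-labda-8(17),14-dien-19-oate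
Product: 28 13-(triethylsilyloxy)-5β-labda-8(17),14-dien-19-oic acid
Conditions: NaSCH2CH3, DMF, 80 °C; then cold aq. NaHSO4
Reagents that add atoms: none
Why: SN2 O-demethylation by the thiolate attacks the methyl carbon and so bypasses the shielded neopentyl carbonyl, leaving the silyl ether, both alkenes and all stereocentres untouched.

Step 19
Reactants: 28 13-(triethylsilyloxy)-5β-labda-8(17),14-dien-19-oic acid
Product: 29 (13R)-13-hydroxy-5β-labda-8(17),14-dien-19-oic acid
Conditions: Bu4NF, THF, 40 °C; aq. NH4Cl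
Reagents that add atoms: none
Why: Fluoride-induced desilylation frees the tertiary allylic alcohol without acid, so C13 cannot ionise.

Step 20
Reactants: 29 (13R)-13-hydroxy-5β-labda-8(17),14-dien-19-oic acid
Product: 31 (13R)-13-acetoxy-5β-labda-8(17),14-dien-19-oic acid, via mixed anhydride 30 (not isolated)
Conditions: Ac2O, Et3N, 4-(dimethylamino)pyridine, CH2Cl2, rt to 40 °C; then THF/H2O, NaHCO3, rt; acidify to pH 4
Reagents that add atoms: acetic anhydride, CC(=O)OC(C)=O
Why: Nucleophile-catalysed acylation (acylpyridinium transfer) esterifies the tertiary alcohol with retention at C13, and the mixed anhydride formed at the carboxyl group should be hydrolysed selectively on aqueous work-up because the tertiary acetate is far less electrophilic.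

**Compound list**

1 | 2,2-dimethoxyacetaldehyde | COC(OC)C=O | starting material
2 | methyl 2-(triphenylphosphoranylidene)propanoate | COC(=O)C(C)=P(c1ccccc1)(c1ccccc1)c1ccccc1 | starting material
3 | methyl (2E)-4,4-dimethoxy-2-methylbut-2-enoate | COC(=O)/C(C)=C/C(OC)OC | intermediate
4 | (3E)-4-methoxybut-3-en-2-one | CO/C=C/C(C)=O | starting material
5 | (2S,5S)-2,5-diphenylpyrrolidine | N1[C@H](c2ccccc2)CC[C@H]1c1ccccc1 | starting material
6 | (3E)-4-[(2S,5S)-2,5-diphenylpyrrolidin-1-yl]but-3-en-2-one | CC(=O)/C=C/N1[C@H](c2ccccc2)CC[C@H]1c1ccccc1 | intermediate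
7 | (2S,5S)-1-[(1E)-3-(tert-butyldimethylsilyloxy)buta-1,3-dien-1-yl]-2,5-diphenylpyrrolidine | C=C(O[Si](C)(C)C(C)(C)C)/C=C/N1[C@H](c2ccccc2)CC[C@H]1c1ccccc1 | intermediate
8 | silyl enol ether cycloadduct: methyl 4-(tert-butyldimethylsilyloxy)-6-(dimethoxymethyl)-2-[(2S,5S)-2,5-diphenylpyrrolidin-1-yl]-1-methylcyclohex-3-ene-1-carboxylate (ester trans to the acetal carbon; amine drawn endo, this centre is lost) | CC(C)(C)[Si](C)(C)OC1=C[C@H](N2[C@H](c3ccccc3)CC[C@H]2c2ccccc2)[C@](C)(C(=O)OC)[C@@H](C(OC)OC)C1 | intermediate (not isolated)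
9 | beta-amino ketone: methyl 6-(dimethoxymethyl)-2-[(2S,5S)-2,5-diphenylpyrrolidin-1-yl]-1-methyl-4-oxocyclohexane-1-carboxylate | O=C1C[C@H](N2[C@H](c3ccccc3)CC[C@H]2c2ccccc2)[C@](C)(C(=O)OC)[C@@H](C(OC)OC)C1 | intermediate (not isolated)
10 | methyl (1S,6S)-6-(dimethoxymethyl)-1-methyl-4-oxocyclohex-2-ene-1-carboxylate (ring C1, C6, C4 = labdane C4, C5, C1; ester trans to the acetal carbon) | O=C1C=C[C@](C)(C(=O)OC)[C@@H](C(OC)OC)C1 | intermediate
11 | (R)-linalool, (3R)-3,7-dimethylocta-1,6-dien-3-ol | C=C[C@@](C)(CCC=C(C)C)O | starting material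
12 | triethyl{[(3R)-3,7-dimethylocta-1,6-dien-3-yl]oxy}silane | C=C[C@@](C)(CCC=C(C)C)O[Si](CC)(CC)CC | intermediate
13 | (2E,6R)-2,6-dimethyl-6-(triethylsilyloxy)octa-2,7-dienal | C=C[C@@](C)(CC/C=C(\C)C=O)O[Si](CC)(CC)CC | intermediate (not isolated)
14 | (2E,6R)-2,6-dimethyl-6-(triethylsilyloxy)octa-2,7-dien-1-ol | C=C[C@@](C)(CC/C=C(\C)CO)O[Si](CC)(CC)CC | intermediate
15 | (2E,6R)-2,6-dimethyl-6-(triethylsilyloxy)octa-2,7-dien-1-yl methanesulfonate | C=C[C@@](C)(CC/C=C(\C)COS(C)(=O)=O)O[Si](CC)(CC)CC | intermediate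
16 | methyl (1S,6S)-6-(dimethoxymethyl)-4-{[(2E,6R)-2,6-dimethyl-6-(triethylsilyloxy)octa-2,7-dien-1-yl]oxy}-1-methylcyclohexa-2,4-diene-1-carboxylate | C=C[C@@](C)(CC/C=C(\C)COC1=C[C@H](C(OC)OC)[C@@](C)(C(=O)OC)C=C1)O[Si](CC)(CC)CC | intermediate
17 | methyl 6,6-dimethoxy-1-oxo-13-(triethylsilyloxy)-20-nor-6,7-secolabda-2,7,14-trien-19-oate (10-H; C9 arm on C10 trans to C6) | C=C[C@@](C)(CC[C@@H](C(C)=C)[C@@H]1C(=O)C=C[C@](C)(C(=O)OC)[C@H]1C(OC)OC)O[Si](CC)(CC)CC | intermediate
18 | methyl 6,6-dimethoxy-1-oxo-13-(triethylsilyloxy)-6,7-secolabda-2,7,14-trien-19-oate (10β-methyl; C9 arm cis to C6) | C=C[C@@](C)(CC[C@@H](C(C)=C)[C@@]1(C)C(=O)C=C[C@](C)(C(=O)OC)[C@H]1C(OC)OC)O[Si](CC)(CC)CC | intermediate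
19 | methyl 6,6-dimethoxy-1-oxo-13-(triethylsilyloxy)-6,7-secolabda-7,14-dien-19-oate | C=C[C@@](C)(CC[C@@H](C(C)=C)[C@@]1(C)C(=O)CC[C@](C)(C(=O)OC)[C@H]1C(OC)OC)O[Si](CC)(CC)CC | intermediate
20 | C1 4-methylbenzenesulfonylhydrazone of 19 | C=C[C@@](C)(CC[C@@H](C(C)=C)[C@@]1(C)C(=NNS(=O)(=O)c2ccc(C)cc2)CC[C@](C)(C(=O)OC)[C@H]1C(OC)OC)O[Si](CC)(CC)CC | intermediate
21 | N-boryl hydrazide (C1–H, N-benzodioxaborolyl, N′-tosyl) | C=C[C@@](C)(CC[C@@H](C(C)=C)[C@@]1(C)C(N(NS(=O)(=O)c2ccc(C)cc2)B2Oc3ccccc3O2)CC[C@](C)(C(=O)OC)[C@H]1C(OC)OC)O[Si](CC)(CC)CC | intermediate (not isolated)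
22 | methyl 6,6-dimethoxy-13-(triethylsilyloxy)-6,7-secolabda-7,14-dien-19-oate | C=C[C@@](C)(CC[C@@H](C(C)=C)[C@@]1(C)CCC[C@](C)(C(=O)OC)[C@H]1C(OC)OC)O[Si](CC)(CC)CC | intermediate
23 | methyl 6-oxo-13-(triethylsilyloxy)-6,7-secolabda-7,14-dien-19-oate; methyl (1S,2S,3R)-2-formyl-1,3-dimethyl-3-[(3S,6R)-2,6-dimethyl-6-(triethylsilyloxy)octa-1,7-dien-3-yl]cyclohexane-1-carboxylate | C=C[C@@](C)(CC[C@@H](C(C)=C)[C@@]1(C)CCC[C@](C)(C(=O)OC)[C@H]1C=O)O[Si](CC)(CC)CC | intermediate (key-step precursor)
24 | methyl 6β-hydroxy-13-(triethylsilyloxy)-5β-labda-8(17),14-dien-19-oate (cis-fused, 6R) | C=C[C@@](C)(CC[C@H]1C(=C)C[C@@H](O)[C@H]2[C@]1(C)CCC[C@]2(C)C(=O)OC)O[Si](CC)(CC)CC | intermediate (key-step product)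
25 | sodium O-(C6) dithiocarbonate of 24 | C=C[C@@](C)(CC[C@H]1C(=C)C[C@@H](OC(=S)[S-])[C@H]2[C@]1(C)CCC[C@]2(C)C(=O)OC)O[Si](CC)(CC)CC.[Na+] | intermediate (not isolated)
26 | O-(C6) S-methyl dithiocarbonate of 24 | C=C[C@@](C)(CC[C@H]1C(=C)C[C@@H](OC(=S)SC)[C@H]2[C@]1(C)CCC[C@]2(C)C(=O)OC)O[Si](CC)(CC)CC | intermediate
27 | methyl 13-(triethylsilyloxy)-5β-labda-8(17),14-dien-19-oate | C=C[C@@](C)(CC[C@H]1C(=C)CC[C@H]2[C@]1(C)CCC[C@]2(C)C(=O)OC)O[Si](CC)(CC)CC | intermediate
28 | 13-(triethylsilyloxy)-5β-labda-8(17),14-dien-19-oic acid | C=C[C@@](C)(CC[C@H]1C(=C)CC[C@H]2[C@]1(C)CCC[C@]2(C)C(=O)O)O[Si](CC)(CC)CC | intermediate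
29 | (13R)-13-hydroxy-5β-labda-8(17),14-dien-19-oic acid | C=C[C@@](C)(CC[C@H]1C(=C)CC[C@H]2[C@]1(C)CCC[C@]2(C)C(=O)O)O | intermediate
30 | mixed acetic anhydride of the 13-acetate | C=C[C@@](C)(CC[C@H]1C(=C)CC[C@H]2[C@]1(C)CCC[C@]2(C)C(=O)OC(C)=O)OC(C)=O | intermediate (not isolated)
31 | (13R)-13-acetoxy-5β-labda-8(17),14-dien-19-oic acid | C=C[C@@](C)(CC[C@H]1C(=C)CC[C@H]2[C@]1(C)CCC[C@]2(C)C(=O)O)OC(C)=O | target

**Step count**

Total steps: 20. Longest linear sequence: 16 steps (steps 2–4, then 8–20; the linalool branch, steps 5–7 then 8–20, is equally long).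

**Steps most likely to fail**

Step 4. The trisubstituted enoate may add too slowly for the diene to survive, and facial discrimination by the auxiliary may be incomplete at 80 °C, which would erode the enantiomeric purity of 10. The fallback replaces auxiliary control by catalyst control with a more reactive dienophile; it sets out from 1 and comes back at 10. Wittig reaction of 1 with commercial 2-(triphenylphosphoranylidene)propanal gives (2E)-4,4-dimethoxy-2-methylbut-2-enal F1. Its cycloaddition with commercial (1E)-3-(tert-butyldimethylsilyloxy)-N,N-dimethylbuta-1,3-dien-1-amine under [Cr(salen)]SbF6 (trivalent chromium; salen = dianion of trans-N,N′-bis(3,5-di-tert-butylsalicylidene)cyclohexane-1,2-diamine; one enantiomer, whichever leads to the (1S,6S) enone; CH2Cl2, −40 °C) gives the silyl enol ether cycloadduct F2. Bu4NF/AcOH unmasks it through the beta-amino ketone F3 to the formyl enone F4. Pinnick oxidation gives the acid F5, and MeI/K2CO3 returns 10. F4 and F5 are vinylogous 1,3-dicarbonyl compounds and would be taken on without storage.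

Step 8. Alkylation of the dienolate at carbon (C10 attacking the allylic CH2, which gives the untransposed linear product) may compete with O-alkylation. The fallback uses an ester-tethered rearrangement in place of the enol ether; it sets out from 14 and 10 and comes back at 17. Alcohol 14 and 1,1′-carbonyldiimidazole give the imidazole-1-carboxylate F6. Acylation of the lithium dienolate of 10 (LiN(SiMe3)2, THF, −78 °C; then F6, BF3·OEt2) gives the allyl beta-keto ester F7. Its sodium enolate (NaH, toluene, 110 °C) should undergo the Carroll rearrangement to the beta-keto acid F8, which loses CO2 on acidic work-up to give 17. The C9 configuration would rest on a chair transition state of the chelated ester enolate.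

Step 15. The tertiary allylic silyl ether may ionise, or chloride may be captured at C8, before the aldehyde, which sits between two quaternary carbons, closes. The fallback uses an acylium ion instead of the complexed aldehyde as enophile; it sets out from 23 and comes back at 24 or, if the C6 epimer forms, at 27. Pinnick oxidation of 23 gives the acid F9, and 1-chloro-N,N,2-trimethylprop-1-en-1-amine converts it into the acid chloride F10. SnCl4 (CH2Cl2, −78 °C) should promote intramolecular acylation of the 2-propenyl group with loss of a C17 proton (acyl-ene reaction) to the 6-oxo-8(17)-ene F11. F11 is reduced at once (Luche reduction: NaBH4, CeCl3·7H2O, MeOH, −78 °C) so that C5 has no time to epimerise. The alcohol is 24 or its 6α epimer F12; F12 would pass through the conditions of steps 16 and 17 (sodium xanthate F13, xanthate F14) and rejoin the route at 27.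

**Further compounds**

F1 | step 4 | (2E)-4,4-dimethoxy-2-methylbut-2-enal | O=C/C(C)=C/C(OC)OC
F2 | step 4 | 4-(tert-butyldimethylsilyloxy)-6-(dimethoxymethyl)-2-(dimethylamino)-1-methylcyclohex-3-ene-1-carbaldehyde (formyl trans to the acetal carbon) | CC(C)(C)[Si](C)(C)OC1=C[C@H](N(C)C)[C@](C)(C=O)[C@@H](C(OC)OC)C1
F3 | step 4 | 6-(dimethoxymethyl)-2-(dimethylamino)-1-methyl-4-oxocyclohexane-1-carbaldehyde | O=C1C[C@H](N(C)C)[C@](C)(C=O)[C@@H](C(OC)OC)C1
F4 | step 4 | (1S,6S)-6-(dimethoxymethyl)-1-methyl-4-oxocyclohex-2-ene-1-carbaldehyde | O=C1C=C[C@](C)(C=O)[C@@H](C(OC)OC)C1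
F5 | step 4 | (1S,6S)-6-(dimethoxymethyl)-1-methyl-4-oxocyclohex-2-ene-1-carboxylic acid | O=C1C=C[C@](C)(C(=O)O)[C@@H](C(OC)OC)C1
F6 | step 8 | (2E,6R)-2,6-dimethyl-6-(triethylsilyloxy)octa-2,7-dien-1-yl 1H-imidazole-1-carboxylate | C=C[C@@](C)(CC/C=C(\C)COC(=O)n1ccnc1)O[Si](CC)(CC)CC
F7 | step 8 | allyl beta-keto ester: C10 (2E,6R)-2,6-dimethyl-6-(triethylsilyloxy)octa-2,7-dien-1-yl carboxylate of 10 | C=C[C@@](C)(CC/C=C(\C)COC(=O)C1C(=O)C=C[C@](C)(C(=O)OC)[C@H]1C(OC)OC)O[Si](CC)(CC)CC
F8 | step 8 | beta-keto acid: C10 carboxylic acid of 17 | C=C[C@@](C)(CC[C@@H](C(C)=C)C1(C(=O)O)C(=O)C=C[C@](C)(C(=O)OC)[C@H]1C(OC)OC)O[Si](CC)(CC)CC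
F9 | step 15 | 19-methyl hydrogen 13-(triethylsilyloxy)-6,7-secolabda-7,14-diene-6,19-dioate (C6 acid of 23) | C=C[C@@](C)(CC[C@@H](C(C)=C)[C@@]1(C)CCC[C@](C)(C(=O)OC)[C@H]1C(=O)O)O[Si](CC)(CC)CC
F10 | step 15 | C6 acid chloride of F9 | C=C[C@@](C)(CC[C@@H](C(C)=C)[C@@]1(C)CCC[C@](C)(C(=O)OC)[C@H]1C(Cl)=O)O[Si](CC)(CC)CC
F11 | step 15 | methyl 6-oxo-13-(triethylsilyloxy)-5β-labda-8(17),14-dien-19-oate | C=C[C@@](C)(CC[C@H]1C(=C)CC(=O)[C@H]2[C@]1(C)CCC[C@]2(C)C(=O)OC)O[Si](CC)(CC)CC
F12 | step 15 | methyl 6α-hydroxy-13-(triethylsilyloxy)-5β-labda-8(17),14-dien-19-oate | C=C[C@@](C)(CC[C@H]1C(=C)C[C@H](O)[C@H]2[C@]1(C)CCC[C@]2(C)C(=O)OC)O[Si](CC)(CC)CC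
F13 | step 15 | sodium O-(C6) dithiocarbonate of F12 | C=C[C@@](C)(CC[C@H]1C(=C)C[C@H](OC(=S)[S-])[C@H]2[C@]1(C)CCC[C@]2(C)C(=O)OC)O[Si](CC)(CC)CC.[Na+]
F14 | step 15 | O-(C6) S-methyl dithiocarbonate of F12 | C=C[C@@](C)(CC[C@H]1C(=C)C[C@H](OC(=S)SC)[C@H]2[C@]1(C)CCC[C@]2(C)C(=O)OC)O[Si](CC)(CC)CC
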